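1. An invariant governs these flasks: free partner, plus one partner in each first product, two in each bis adduct or over-reaction product and two in each homo dimer, adds up to the charge 0.0300 M.

| flask | substrate | partner | remark | time |
|---|---|---|---|---|
| ash | 0.0078 M (fed, over 25 min) | 0.030 M | run made earlier |  |
| larch | 0.070 M (fed, over 25 min) | 0.030 M | run made earlier |  |
| eta | 0.010 M (fed, over 25 min) | 0.0300 M |  | 25 min |
| theta | 0.020 M (fed, over 25 min) | 0.0300 M |  | 25 min |
| gamma | 0.040 M (fed, over 25 min) | 0.0300 M |  | 25 min |
| zeta | 0.080 M (fed, over 25 min) | 0.0300 M |  | 25 min |

| run | time / min | bis adduct / % |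
|---|---|---|
| ash | 3.00 | 1.5 |
| ash | 6.00 | 3.7 |
| ash | 10.0 | 9.2 |
| ash | 12.0 | 17.7 |
| larch | 1.00 | 0.1 |
| larch | 2.50 | 0 |
| larch | 5.00 | 1.3 |
| larch | 12.0 | 7.5 |

(scatter of a reading: 1 percentage point)

- what may be going on: substrate + partner -> first product; partner + first product -> bis adduct; bis adduct -> over-reaction product; 2 partner -> homo dimer
- percentages count the whole charge, also what has not yet gone in
- "hardly changes" means that all values lie within two and a half points (for a concentration: within two and a half percent of the largest)

- [bis adduct] at the end for eta, theta, gamma, zeta, in this order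
- how the row runs (falls all the way / falls, then rises / hardly changes / rises all the way / rises, then falls)

2. The substrate dose draws on that fixed charge at a steady rate, so the flask has a natural clock. Gamma reaches in 18.8 min its equivalence time T = t_f·c_B/c_A, the moment at which the dosed substrate equals the partner charged. Here t_f is the dosing time, c_A the whole substrate charge and c_B the partner charge.

3. At the start, the dose rate c_A/t_f is 4.00 × 10⁻⁴ M min⁻¹ in eta and 0.00320 M min⁻¹ in zeta. That is a factor of 8.00, or 0.903 decades.

4. The earlier runs show the slowing. From ash to larch the dose rate gains 0.953 decades, but the bis adduct read at 12.0 min gains 0.580 decades, from 0.00138 M to 0.00525 M. As a reading, larch has therefore lost a factor of 2.36. Its T, 10.7 min, comes earlier than that reading, whereas the T of ash is 96.2 min.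

5. T marks no onset of the slowing: partner is drawn on from the first dose. The decimal logarithm of T/t_f is 0.176 for theta, whose T comes later than the end of dosing, and −0.125 for gamma, whose T comes earlier than that end. My own reckoning puts the turn between theta and gamma, near T = t_f.

6. The forecast gives 0.0045 M, 0.0065 M, 0.0075 M and 0.0058 M, so the row rises, then falls. Its ground: “Fast feeding therefore starves the second step”.

    substrate + partner → first product (k = 15.0 M⁻¹ min⁻¹)
    partner + first product → bis adduct (k = 5.50 M⁻¹ min⁻¹)
    bis adduct → over-reaction product (k = 0.00580 min⁻¹)
    2 partner → homo dimer (k = 0.290 M⁻¹ min⁻¹)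

The flask gives 0.00431 M, 0.00623 M, 0.00638 M and 0.00527 M, so the row rises, then falls, as forecast, though gamma stands at 0.00638 M against the forecast's 0.0075 M. Gamma's partner falls from 30.6% of its charge at 12.5 min to 1.26% at 25.0 min, and gamma's T of 18.8 min lies between those times. The row turns at 0.029 M, where T is 25.9 min against a dosing time of 25 min. In zeta, T is 9.38 min, earlier than 12.5 min, when zeta's partner stands at 8.47%.

The numbers in the tables were computed with made-up constants.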